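At early times in east the substrate has a half-life of 0.14 s against the coupling partner as charged, short against the 50 s of the run, so I reckon by how the partner is shared out, not by the clock.

    substrate + coupling partner → mono adduct (k1 = 5390 L mol⁻¹ s⁻¹)
    coupling partner + mono adduct → bis adduct (k2 = 2090 L mol⁻¹ s⁻¹)
    coupling partner + bis adduct → tris adduct (k3 = 8150 L mol⁻¹ s⁻¹)
    coupling partner + tris adduct ⇌ idle adduct, settled at all times (K4 = 3200 L mol⁻¹)
    coupling partner → decomposed reagent (k5 = 0.342 s⁻¹)

| setting | east | west |
|---|---|---|
| substrate | 0.50 mM | 0.50 mM |
| coupling partner | 1.80 equiv | 3.60 equiv |
| time | 50 s | 50 s |

- what is said of tris adduct includes idle adduct
- run time (east): 50 s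

- which of these there is most of at the end, counted by the substrate in it, east (tris adduct / substrate / bis adduct / mono adduct)
- which of these there is most of at the end, counted by the substrate in it, west (tris adduct / substrate / bis adduct / mono adduct)
- final amount of the leader among these, as a percentage of the substrate charged, in east
- final amount of the leader among these, as a percentage of the substrate charged, in west

1. First addition alone: each substrate takes one partner, and east charges 1.80 equiv, more than that one, so at this stage of my reckoning east ends with mono adduct and spare partner.

2. Now decomposition. It and the first addition both run on free partner, so the ratio of their rates doesn't depend on c(coupling partner). I call that ratio the leak, 0.127: the equivalents of partner decomposed each time free substrate falls by a factor e. It is the decomposition constant over the first addition's constant times c(substrate) as charged. With x the natural logarithm of substrate charged over substrate left, the equivalents lost are the leak times x.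

3. Now the later additions. In east as charged, bis adduct has a shorter half-life by its next step than mono adduct by its own, so I count bis and tris as one pool at 3 partners. With a = e^(−x) and ρ = 0.388, the mono share is m = (a^ρ − a)/(1 − ρ). The charge must equal 3(1 − a) − 2m plus the leak times x.

For east, x = 2 puts mono adduct at 53.1% and the pool at 33.4%, and it needs 1.79 equivalents, close to the 1.80 equiv charged.

For west, x = 7 puts mono adduct at 10.7% and the pool at 89.2%, and it needs 3.67 equivalents, slightly over the 3.60 equiv charged. So in west x lies slightly lower, with mono adduct a little above that figure and the pool a little below its figure.

4. Last, the idle adduct. Its ratio to tris adduct is the balance constant times free partner, 2.9 at the start in east, so it empties as free partner falls, and the leak stands.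

The forecast gives mono adduct at 51.4% in east and tris adduct at 84.8% in west, holding of the coupling partner that “decomposition finishes it off and the idle adduct only holds it briefly”. My mono adduct for east is higher, and my west figure is the pool, not tris adduct by itself.

East ends with mono adduct at 51.4%, and west with tris adduct at 84.7%. In east the free coupling partner, the limiting reagent, stands at 0% of its charge at the end, with 10.9% of the substrate left. The leak turns that substrate into 0.141 mM of partner lost, and east holds 0.141 mM of decomposed reagent. In the neighbour with 0.12 mM of substrate the leak is 0.529, and its 25% of substrate left gives 0.0880 mM, while that flask holds 0.0886 mM of decomposed reagent.

The constants used here are those of an exercise.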